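The earlier runs and the new flask were generated by integration with made-up constants; noise was put on by code.

- My vessel was a closed, stirred flask at constant temperature holding L, Z and the catalyst Q, and my decision was when to stop it: 5.0 min (zeta) or 8.0 min (theta), on the same charge.

| flask | L | Z | Q | remark | time |
|---|---|---|---|---|---|
| Friday's | 0.050 M | 0.0525 M | 3.4 mM | run made earlier |  |
| Wednesday's | 0.050 M | 0.0525 M | 7.5 mM | run made earlier |  |
| Saturday's | 0.050 M | 0.026 M | 5 mM | run made earlier |  |
| theta | 0.050 M | 0.0525 M | 5.0 mM |  | 8.0 min |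
| zeta | 0.050 M | 0.0525 M | 5.0 mM |  | 5.0 min |

| run | time / min | D / % |
|---|---|---|
| Friday's | 0.417 | 0.3 |
| Friday's | 1.33 | 5.2 |
| Friday's | 2.00 | 6.4 |
| Friday's | 3.00 | 10.0 |
| Friday's | 5.00 | 13.0 |
| Wednesday's | 0.417 | 0 |
| Wednesday's | 1.33 | 8.7 |
| Wednesday's | 2.00 | 13.1 |
| Wednesday's | 3.00 | 21.3 |
| Wednesday's | 5.00 | 28.9 |
| Saturday's | 0.417 | 0.4 |
| Saturday's | 0.667 | 2.4 |
| Saturday's | 1.33 | 3.8 |
| Saturday's | 2.50 | 6.9 |
| Saturday's | 5.00 | 13.1 |

(readings scatter by 1 percentage point)

- the numbers in the tables scatter with a standard deviation of 1 percentage point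

- the winner by amount of D, in percent of the L charged; "neither" if no more than 2 percentage points parts them (theta / zeta / neither)
- how much D is there at the end, in percent of the L charged: theta
- how much D is there at the end, in percent of the L charged: zeta

- I replaced each curve by its mean slope. Friday's run gave 0.382 min⁻¹ and Wednesday's 0.385 min⁻¹, and pooled they gave 0.384 min⁻¹: the concentration of D made per concentration of Q charged and per minute, which I call the mean turnover rate (usually, turnover frequency).
- With 5.0 mM of Q, that mean put zeta at 19.2%.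
- Carried on to theta, the same mean gave 30.8%, but that was an error, since the curves bend: the pooled reading from 3.00 min to 5.00 min was 0.243 min⁻¹, less than the 0.479 min⁻¹ before it.
- At that late rate, the extra 3.00 min gained 7.3 points. Cutting the rate once more by the same factor, 0.507, I still reckoned 3.7 points, more than the margin of 2 points. So I chose to leave the flask longer, expecting about 26.5% in theta if the late rate held, and less if it fell further.
- The forecast said theta, with 26% (22.5% to 30%) against 19% (17% to 21%), on these words: “This points to catalyst decay”.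
- Theta gave 27.3% and zeta 20.4%, a gain of 6.9 points, which is a mean turnover rate of 0.228 min⁻¹ over the added time.

    Z + Q ⇌ G (K = 27.0 M⁻¹, k = 69.0 M⁻¹ min⁻¹)
    G → E (k = 2.60 min⁻¹)
    L + E ⇌ X (K = 1900 M⁻¹, k = 140 M⁻¹ min⁻¹)
    X ⇌ Q + D (K = 0.110 M, k = 3.50 min⁻¹)
    D ⇌ J (K = 1.30, k = 0.210 min⁻¹)

- The neighbouring flask is theta with 0.089 M of Z. Saturday's run, with 0.026 M of Z, read 0.262 min⁻¹, less than 0.384 min⁻¹, so from these readings I took the mean turnover rate to go as Z to the power 0.546. That took theta's 0.341 min⁻¹ to 0.454 min⁻¹, or 36.4% of D, and the neighbouring flask gave 34.5%.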